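**Retrosynthetic overview**
1. The ring C–Br bond and the final position of the ring alkene come last: an ionic ene-type bromination of a cyclohexene whose double bond sits next to the CMe2 carbon.
2. The side-chain C–Cl comes from a bromomethyl enone by CBS reduction and invertive chlorination, so no alkene bromochlorination is used.
3. The bromomethyl enone comes from a cyclohexenyl triflate and a two-carbon stannane (Stille coupling, then NBS).
4. Key step: a chloriranium-triggered 6-endo alkyne cyclisation of an acyclic chlorohydrin forms the only ring (the cyclohexene), sets the ring C–Cl centre and fixes the alkene position.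
5. The chlorohydrin comes from 6-methylhept-5-en-1-yne (Shi epoxidation, HCl), made from homoprenyl bromide and acetylide.

Assumption: compounds 1, 2 and 8 and both chiral catalysts are bought; two operations run in one flask count as one step.

**Step 1**
Reactants: 1 5-bromo-2-methylpent-2-ene; 2 lithium acetylide–ethylenediamine complex
Product: 3 6-methylhept-5-en-1-yne
Conditions: LiC≡CH·H2NCH2CH2NH2 (1.3 equiv), DMSO, 10 → 25 °C
Reagents that add atoms: none
Why: SN2 alkylation of lithium acetylide by a primary homoallylic bromide in DMSO is a standard terminal-alkyne synthesis that leaves the trisubstituted alkene untouched, no stereocentre being formed.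

**Step 2**
Reactants: 3 6-methylhept-5-en-1-yne
Product: 4 (3S)-3-(but-3-yn-1-yl)-2,2-dimethyloxirane
Conditions: L-fructose-derived Shi ketone (1,2:4,5-di-O-isopropylidene-β-L-erythro-2,3-hexodiulo-2,6-pyranose, 30 mol %), Oxone (2KHSO5·KHSO4·K2SO4), K2CO3, Bu4NHSO4, aq Na2B4O7 buffer, MeCN–CH2(OMe)2, 0 °C
Reagents that add atoms: Oxone, active component potassium peroxymonosulfate KHSO5, SMILES [K+].[O-]S(=O)(=O)OO
Why: Shi asymmetric epoxidation, in which the chiral dioxirane made from the ketone and KHSO5 attacks the electron-rich trisubstituted alkene through a spiro transition state while the terminal alkyne is inert; the usual D-fructose-derived ketone gives the (R)-oxirane from R-CH=CMe2 olefins, so its L-series antipode sets the (3S) centre.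

**Step 3**
Reactants: 4 (3S)-3-(but-3-yn-1-yl)-2,2-dimethyloxirane
Product: 5 (3S)-2-chloro-2-methylhept-6-yn-3-ol
Conditions: HCl (1 M in Et2O, 1.1 equiv), Et2O, −40 → 0 °C
Reagents that add atoms: hydrogen chloride, SMILES Cl
Why: Acid-mediated Markovnikov epoxide opening places chloride on the tertiary carbon and does not touch the C–O bond of the stereocentre, which therefore stays (S), and any minor regioisomer from invertive attack at the secondary carbon would feed the same cation in step 4.

**Step 4**
Reactants: 5 (3S)-2-chloro-2-methylhept-6-yn-3-ol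
Product: 7 (4R)-4-chloro-3,3-dimethylcyclohex-1-en-1-yl trifluoromethanesulfonate, via secondary triflate 6 (not isolated)
Conditions: Tf2O (1.1 equiv), 2,6-di-tert-butyl-4-methylpyridine (1.5 equiv), CH2Cl2, −78 → 0 °C
Reagents that add atoms: trifluoromethanesulfonic anhydride, SMILES O=S(=O)(OS(=O)(=O)C(F)(F)F)C(F)(F)F
Why: Proposed new method: the triflate of the secondary alcohol is expelled by the anti-periplanar tertiary chlorine (1,2-chlorine shift) to give a configurationally stable 2,2-dimethylchloriranium ion with inversion at the former carbinol carbon, its tertiary carbon is attacked by the terminal alkyne carbon in a 6-endo closure (the 5-exo mode would need a primary vinyl cation) and the cyclohexenyl cation collapses with triflate, so that (S)-C–O becomes (R)-C–Cl and the alkene is locked next to the quaternary carbon, a regiochemistry that enolisation of the parent ketone would not give; the closest known reaction types are the enantiospecific solvolysis of β-chloro sulfonates through chloriranium ions, bromonium generation from bromohydrin derivatives for polyene cyclisation, and alkyne-participated solvolyses that give cyclohexenyl trifluoroacetates or triflates.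

**Step 5**
Reactants: 7 (4R)-4-chloro-3,3-dimethylcyclohex-1-en-1-yl trifluoromethanesulfonate; 8 tributyl(1-ethoxyvinyl)stannane
Product: 10 2-bromo-1-[(4R)-4-chloro-3,3-dimethylcyclohex-1-en-1-yl]ethan-1-one, via ethoxydiene 9 (not isolated)
Conditions: Pd(PPh3)4 (5 mol %), LiCl (3 equiv), THF, 65 °C; then NBS (1.05 equiv), THF–H2O 4:1, 0 °C
Reagents that add atoms: N-bromosuccinimide, SMILES O=C1CCC(=O)N1Br; water, SMILES O
Why: Stille coupling of the alkenyl triflate (LiCl-assisted, secondary alkyl chloride inert) installs a 1-ethoxyvinyl group, whose enol ether carbon is then brominated by NBS and hydrolysed to the bromomethyl ketone, no stereocentre being formed.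

**Step 6**
Reactants: 10 2-bromo-1-[(4R)-4-chloro-3,3-dimethylcyclohex-1-en-1-yl]ethan-1-one
Product: 11 (1R)-2-bromo-1-[(4R)-4-chloro-3,3-dimethylcyclohex-1-en-1-yl]ethan-1-ol
Conditions: (R)-2-methyl-CBS-oxazaborolidine [(3aR)-1-methyl-3,3-diphenyltetrahydro-1H,3H-pyrrolo[1,2-c][1,3,2]oxazaborole, 15 mol %], catecholborane (1.5 equiv), toluene, −78 °C; aq NaOH work-up
Reagents that add atoms: none
Why: Corey–Bakshi–Shibata reduction, in which the oxazaborolidine–borane complex binds the ketone with the cyclohexenyl group as the large and CH2Br as the small substituent and delivers hydride 1,2 to one face under reagent control, the (R)-catalyst giving the (1R)-bromohydrin.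

**Step 7**
Reactants: 11 (1R)-2-bromo-1-[(4R)-4-chloro-3,3-dimethylcyclohex-1-en-1-yl]ethan-1-ol
Product: 12 (4R)-1-[(1S)-2-bromo-1-chloroethyl]-4-chloro-3,3-dimethylcyclohex-1-ene
Conditions: PPh3 (1.2 equiv), hexachloroacetone (3 equiv), CH2Cl2, −20 → 0 °C
Reagents that add atoms: hexachloroacetone, SMILES O=C(C(Cl)(Cl)Cl)C(Cl)(Cl)Cl
Why: Magid chlorination (Appel type, Ph3P and hexachloroacetone), in which chloride displaces the allylic alkoxyphosphonium group by SN2 with inversion and without allylic transposition, the SN2' terminus being neopentylic, so (1R)-OH becomes (1S)-Cl.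

**Step 8**
Reactants: 12 (4R)-1-[(1S)-2-bromo-1-chloroethyl]-4-chloro-3,3-dimethylcyclohex-1-ene
Product: 13 (4R,6S)-6-bromo-1-[(1S)-2-bromo-1-chloroethyl]-4-chloro-5,5-dimethylcyclohex-1-ene
Conditions: NBS (1.05 equiv), (CF3)2CHOH–CH2Cl2 1:4, 0 °C, dark
Reagents that add atoms: N-bromosuccinimide, SMILES O=C1CCC(=O)N1Br
Why: Proposed new method: NBS activated by hydrogen bonding to (CF3)2CHOH transfers Br+ to the trisubstituted alkene on the face anti to the pseudoaxial methyl group of the half-chair that keeps chlorine equatorial, the bromine can end only on C2 of 12 because elimination needs the cation on C1 and C3 is quaternary, and succinimide anion then removes a ring C6 proton (the side-chain C–H is deactivated by chlorine) to give the transposed allylic bromide with pseudoaxial Br trans to Cl, which is the (6S) centre of 13; the closest known reaction types are ene-type allylic chlorination or bromination of trisubstituted alkenes by positive-halogen reagents and the bromination–dehydrobromination of 1-substituted cyclohexenes.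

**Compound list**
1 | 5-bromo-2-methylpent-2-ene | CC(C)=CCCBr | starting material
2 | lithium acetylide–ethylenediamine complex | [Li+].[C-]#C.NCCN | starting material
3 | 6-methylhept-5-en-1-yne | CC(C)=CCCC#C | intermediate
4 | (3S)-3-(but-3-yn-1-yl)-2,2-dimethyloxirane | CC1(C)O[C@H]1CCC#C | intermediate
5 | (3S)-2-chloro-2-methylhept-6-yn-3-ol | CC(C)(Cl)[C@@H](O)CCC#C | intermediate
6 | (3S)-2-chloro-2-methylhept-6-yn-3-yl trifluoromethanesulfonate | CC(C)(Cl)[C@@H](OS(=O)(=O)C(F)(F)F)CCC#C | intermediate
7 | (4R)-4-chloro-3,3-dimethylcyclohex-1-en-1-yl trifluoromethanesulfonate | FC(F)(F)S(=O)(=O)OC1=CC(C)(C)[C@H](Cl)CC1 | intermediate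
8 | tributyl(1-ethoxyvinyl)stannane | CCCC[Sn](CCCC)(CCCC)C(=C)OCC | starting material
9 | (4R)-4-chloro-1-(1-ethoxyethenyl)-3,3-dimethylcyclohex-1-ene | CCOC(=C)C1=CC(C)(C)[C@H](Cl)CC1 | intermediate
10 | 2-bromo-1-[(4R)-4-chloro-3,3-dimethylcyclohex-1-en-1-yl]ethan-1-one | O=C(CBr)C1=CC(C)(C)[C@H](Cl)CC1 | intermediate
11 | (1R)-2-bromo-1-[(4R)-4-chloro-3,3-dimethylcyclohex-1-en-1-yl]ethan-1-ol | O[C@@H](CBr)C1=CC(C)(C)[C@H](Cl)CC1 | intermediate
12 | (4R)-1-[(1S)-2-bromo-1-chloroethyl]-4-chloro-3,3-dimethylcyclohex-1-ene | Cl[C@H](CBr)C1=CC(C)(C)[C@H](Cl)CC1 | intermediate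
13 | (4R,6S)-6-bromo-1-[(1S)-2-bromo-1-chloroethyl]-4-chloro-5,5-dimethylcyclohex-1-ene | CC1(C)[C@H](Cl)CC=C([C@H](Cl)CBr)[C@H]1Br | target

**Totals and risks**
Total step count: 8. Longest linear sequence: 8 steps (1 → 13).

The step most likely to fail is step 4. The alkyne is a weak π-nucleophile, so loss of a methyl proton from the chloriranium ion (giving an isopropenyl allylic chloride) or a methyl shift at the triflate stage can compete. The fallback makes the cation without a neighbouring-group step and sets out from 4. Dichlorotriphenylphosphorane (Ph3PCl2, CH2Cl2, 0 °C) replaces both C–O bonds by C–Cl, with inversion at the secondary carbon, to give (5R)-5,6-dichloro-6-methylhept-1-yne F1. AgOSO2CF3 with 2,6-di-tert-butyl-4-methylpyridine in CH2Cl2–MeNO2 at −40 °C then ionises only the tertiary C–Cl bond, the stereocentre being a spectator. The same 6-endo closure and triflate capture come back to the route at 7.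

Second is step 8. The β-bromo cation may lose the side-chain proton (exocyclic chloroalkene), be trapped by solvent, or form slowly from the electron-poor alkene. The fallback moves the bromination to the ketone stage, where the side chain has no such proton, and sets out from 10.
- Br2 (CH2Cl2, −78 °C) adds trans-diaxially, on the same facial grounds as in step 8, to give 2-bromo-1-[(1R,2S,4R)-1,2-dibromo-4-chloro-3,3-dimethylcyclohexyl]ethan-1-one F2.
- 2,4,6-Collidine (CH2Cl2, 0 → 25 °C) removes HBr from the tertiary bromide and the only anti-periplanar ring hydrogen to give 2-bromo-1-[(4R,6R)-6-bromo-4-chloro-5,5-dimethylcyclohex-1-en-1-yl]ethan-1-one F3. The 6R descriptor arises only from the ranking rule; the geometry is that of 13.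
- The CBS reduction of step 6 gives (1R)-2-bromo-1-[(4R,6R)-6-bromo-4-chloro-5,5-dimethylcyclohex-1-en-1-yl]ethan-1-ol F4.
- The Magid chlorination of step 7 comes back to the route at 13.

Third is step 7. The neighbouring bromine may take part through a bromiranium ion, giving retention or a 1,2-halogen swap. The fallback brings in chlorine by epoxide opening while no bromine is present and sets out from 11.
- K2CO3 in MeOH closes the bromohydrin to (2R)-2-[(4R)-4-chloro-3,3-dimethylcyclohex-1-en-1-yl]oxirane F5 without touching the stereocentre.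
- HCl in Et2O at −78 °C opens the vinyl epoxide at the allylic carbon with inversion to (2S)-2-chloro-2-[(4R)-4-chloro-3,3-dimethylcyclohex-1-en-1-yl]ethan-1-ol F6.
- CBr4 and PPh3 (CH2Cl2, 0 °C) turn the primary alcohol into the bromide, and the route is rejoined at 12.

**Further compounds**
F1 | step 4 | (5R)-5,6-dichloro-6-methylhept-1-yne | CC(C)(Cl)[C@H](Cl)CCC#C
F2 | step 8 | 2-bromo-1-[(1R,2S,4R)-1,2-dibromo-4-chloro-3,3-dimethylcyclohexyl]ethan-1-one | CC1(C)[C@H](Cl)CC[C@@](Br)(C(=O)CBr)[C@H]1Br
F3 | step 8 | 2-bromo-1-[(4R,6R)-6-bromo-4-chloro-5,5-dimethylcyclohex-1-en-1-yl]ethan-1-one | CC1(C)[C@H](Cl)CC=C(C(=O)CBr)[C@H]1Br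
F4 | step 8 | (1R)-2-bromo-1-[(4R,6R)-6-bromo-4-chloro-5,5-dimethylcyclohex-1-en-1-yl]ethan-1-ol | CC1(C)[C@H](Cl)CC=C([C@@H](O)CBr)[C@H]1Br
F5 | step 7 | (2R)-2-[(4R)-4-chloro-3,3-dimethylcyclohex-1-en-1-yl]oxirane | C1O[C@@H]1C2=CC(C)(C)[C@H](Cl)CC2
F6 | step 7 | (2S)-2-chloro-2-[(4R)-4-chloro-3,3-dimethylcyclohex-1-en-1-yl]ethan-1-ol | Cl[C@H](CO)C1=CC(C)(C)[C@H](Cl)CC1
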